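All runs were generated by integration on assumed constants; the scatter is artificial.

The free catalyst in the alpha run starts a conversion that the product then carries on, and the readings show how much of the rate each route supplies.

| flask | starting material | free catalyst | time |
|---|---|---|---|
| alpha | 1.00 M | 0.100 M |  |
| epsilon | 1.00 M | 0.300 M |  |
| theta | 0.500 M | 0.100 M |  |
| beta | 0.500 M | 0.300 M | 94 s |

- alpha run (time / s: [product] / M): 12: 0.026; 24: 0.073; 35: 0.138; 47: 0.247; 59: 0.372; 70: 0.516; 82: 0.661; 94: 0.779
- epsilon run (time / s: [product] / M): 12: 0.073; 24: 0.184; 35: 0.312; 47: 0.467; 59: 0.609; 70: 0.740; 82: 0.838; 94: 0.905
- theta run (time / s: [product] / M): 12: 0.016; 24: 0.043; 35: 0.071; 47: 0.104; 59: 0.148; 70: 0.187; 82: 0.228; 94: 0.281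

(scatter of a reading: 0.003 M)

- order of the initial rate in [starting material], near the charge of the alpha run, the rate being that where two percent of its starting material are product (one fixed amount of product, the same in the runs compared)
- order of the initial rate in [free catalyst], near the charge of the alpha run, the rate being that where two percent of its starting material are product
- product in the beta run at 94 s, as a share of the starting material charged

- Overall: starting material -> product, with free catalyst as catalyst.
- Constant volume, constant temperature.
- Readings of a species count what is bound in complexes too.
- An order is taken over about fifteen percent of the charge, up and down.

The reckoning here, made apart from the forecast, climbs a ladder of time scales. Between 70 s and 94 s of the alpha run, ln([product]/(charge − [product])) climbs steadily, and its slope over the charge reads as a product-route constant of 0.0498 M⁻¹ s⁻¹. The epsilon run, with 0.300 M of free catalyst, reads 0.0503 M⁻¹ s⁻¹, about the same, so across these two runs this slope does not follow the catalyst. The chord over the first 24 s of the alpha run gives 3.04 mM s⁻¹ at the reading 0.026 M, and subtracting the product route there leaves a catalysed rate of 1.78 mM s⁻¹.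

On the lowest rung, that rate makes two percent of the alpha charge, 0.0200 M, in 11.2 s. Next, product in the alpha run doubles by its own route in 13.9 s while [starting material] stays near its charge, a pseudo-first-order growth in product. The alpha run is read for 94 s, shorter than the 562 s the catalysed rate, held constant, needs for the charge. Held constant over those readings, it comes to 0.167 M against the last reading of 0.779 M.

At 0.0200 M in the alpha run, the product route gives 0.977 mM s⁻¹ beside 1.78 mM s⁻¹, a fraction 0.354 of the total. Call this the product share, the part of the rate at a stated amount of product that does not follow the catalyst. Taking the catalysed route as first order in free catalyst, the reckoned order in free catalyst is one minus the share, 0.646. The same subtraction on the theta run gives 1.41 mM s⁻¹, a catalysed order in starting material of 0.340 across the halved charge. Taking the product route as first order in starting material and weighting the two routes gives a reckoned order of 0.574 in starting material.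

The forecast gives 0.6 in starting material, 0.6 in free catalyst and 86% for the beta run, within 80% to 91%, and calls the catalysed route “nearly first order in catalyst”. The reckoning here differs slightly on both orders and sets no figure for the beta run.

The simulation gives 0.40 in starting material, 0.62 in free catalyst and 80.4% for the beta run at 94 s.

    free catalyst + starting material ⇌ catalyst-substrate complex, settled at all times (1.190 M⁻¹)
    catalyst-substrate complex → product + free catalyst (0.04690 s⁻¹)
    starting material + product → 2 product (0.05090 M⁻¹ s⁻¹)
    catalyst-substrate complex + starting material ⇌ doubly bound catalyst, settled at all times (0.9170 M⁻¹)

Where 0.0200 M of product stood in the alpha run, the rate was 0.0026 M s⁻¹, and the reckoned product route of 0.977 mM s⁻¹ makes the product share 0.376 of it, beside the 0.354 reckoned before. One minus that share is 0.624, against the simulated 0.62. Scaling the complex step by the catalyst charge and holding the product step gives the epsilon run 2.25 times the alpha rate, against the simulated 2.2. With that share, the simulated order of 0.40 leaves the complex step an order of 0.0412 in starting material near the alpha charge, against 0.340 read across the halved charge. Afterwards the product step ran on with starting material present, and the alpha run reached a quarter of its charge at 48.0 s.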